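Tuesday's and Friday's flasks carry the same ratio of free catalyst to substrate, 5.00 %, so the same share of target (the selectivity) seemed a safe guess. That was the pitfall.

| flask | substrate | free catalyst | remark | time |
|---|---|---|---|---|
| cedar | 0.16 M | 6 mM | run made earlier |  |
| elm | 0.64 M | 6 mM | run made earlier |  |
| larch | 0.12 M | 15 mM | run made earlier |  |
| Tuesday's | 0.12 M | 6.0 mM |  | 3.0 h |
| Friday's | 0.50 M | 25 mM |  | 3.0 h |

| run | time / h | target / % | isomer of the product / % |
|---|---|---|---|
| cedar | 0.833 | 9.3 | 0 |
| cedar | 1.50 | 11.8 | 0.3 |
| cedar | 2.50 | 13.8 | 3.2 |
| cedar | 3.00 | 14.7 | 2.6 |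
| elm | 0.833 | 9.2 | 2.9 |
| elm | 1.50 | 11.2 | 2.9 |
| elm | 2.50 | 13.8 | 3.5 |
| elm | 3.00 | 15.4 | 1.3 |
| larch | 0.417 | 9.2 | 3.5 |
| larch | 1.00 | 13.7 | 2.9 |
| larch | 2.00 | 17.7 | 4.5 |
| larch | 3.00 | 18.8 | 4.9 |

(readings scatter by 1 percentage point)
- the earlier runs were read with a standard deviation of 1 percentage point
1. the flask that ends with the higher share of target in all that became target or isomer of the product, or "neither" when 2 percentage points or less lies between them (Tuesday's / Friday's / neither)
2. share of target in all that became target or isomer of the product, Tuesday's
3. share of target in all that became target or isomer of the product, Friday's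

The readings did not go by that ratio. Elm held 4.00 times cedar's substrate, yet their last readings of target were 15.4 % and 14.7 %. Larch at 1.00 h read 13.7 % and cedar at 2.50 h read 13.8 %, both at 15.0 mM·h of catalyst times time. So I followed one molecule through its two forks, substrate to target and target on to isomer, and took its chances to go by the dose, free catalyst charged times time: 18.0 mM·h for Tuesday's.

Cedar and elm reach 18.0 mM·h at their last readings and 15.0 mM·h one reading earlier, where larch's second reading also stands, so I pooled these five; they lie at or below Tuesday's dose and do not bracket it, and if the share falls along the dose the pooled value leans high: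

Tuesday's share = 84.1 %

Friday's dose, 75.0 mM·h, which is 4.17 times Tuesday's 18.0 mM·h, lies past larch's last, 45.0 mM·h. Assuming the share keeps falling along the dose, larch's last reading bounds it from above. Holding target at that reading and letting isomer grow in proportion to dose bounds it from below:

above: 79.3 %
below: 69.7 %

By hand I could go no further than the middle, 74.5 %. Tuesday's stood 4.8 points above the upper bound, against a margin of 2 points, so I chose Tuesday's.

The forecast also named Tuesday's, with 85 % (80 % to 90 %) and 76 % (67 % to 83 %), the latter inside my bracket , and said of Friday's, “so this is an extrapolation”.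

The simulation gives 83.7 % for Tuesday's and 75.5 % for Friday's, so Tuesday's ends higher.

    substrate + free catalyst ⇌ target + free catalyst, rate k1*[substrate]*[free catalyst] forward; the back reaction follows from the equilibrium constant (K = 27.5, k = 40.1 M⁻¹ h⁻¹)
    target + free catalyst ⇌ isomer of the product + free catalyst, rate k2*[free catalyst]*[target] forward; the back reaction follows from the equilibrium constant (K = 5.10, k = 74.4 M⁻¹ h⁻¹)
    2 free catalyst → spent catalyst (k = 227 M⁻¹ h⁻¹)

Friday's dose of 75.0 mM·h can be carried further. With 0.062 M of free catalyst, the same flask has a dose of 186 mM·h at 3.00 h. Tuesday's flask, with 18.0 mM·h at 3.0 h, left until 30.0 h reaches 180 mM·h, close to that, and holds 22.7 % target and 9.39 % isomer, a share of 70.8 %. So I read the neighbour off it, expecting that share. The neighbour holds 22.8 % target and 9.50 % isomer, a share of 70.6 %.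

The earlier runs and the new flask stem from a simulated flask from invented constants; noise was put on by code.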